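## Retrosynthetic overview

- The plan rests on two features of the flavanone. The C4 carbonyl is bonded to C4a of ring A, the carbon next to C8a–O1. The C2–O1 bond is a benzylic aryl ether on the para-methoxylated ring B, which acid can ionise. Ring C is therefore closed last, cold and under base, through the C4–C4a bond.
- Target ⇒ its 3'-O-methoxymethyl ether ⇒ (C4–C4a) an open-chain (3S)-3-aryloxy-3-aryl-N-methoxy-N-methylpropanamide with bromine at the future C4a; bromine–lithium exchange and intramolecular acylation (Parham cyclisation) form ring C.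
- C2–O1 ⇒ Mitsunobu inversion of an (R)-β-hydroxy amide by 6-bromo-2,3-dimethoxyphenol; this is where C2 becomes (S).
- (R)-carbinol ⇒ asymmetric transfer hydrogenation of the β-keto amide ⇒ aldol of protected 3-hydroxy-4,5-dimethoxybenzaldehyde with the enolate of N-methoxy-N-methylacetamide, then oxidation. Bromophenol ⇒ ortho-bromination of 2,3-dimethoxyphenol.
- Ring order: rings A and B are bought; ring C is the only ring formed, in step 7.

Key step: step 7

Remark on the chemistry: (2S) in the target corresponds to (3S) in the open-chain ether and, because the etherification inverts, to an (R)-carbinol before it. The three starting materials are assumed to be purchasable.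

## Route

Step 1
Reactants: 1 3-hydroxy-4,5-dimethoxybenzaldehyde
Product: 2 3,4-dimethoxy-5-(methoxymethoxy)benzaldehyde
Conditions: MOMCl, i-Pr2NEt, CH2Cl2, 0 °C to rt
Reagents that add atoms: chloromethyl methyl ether, COCCl
Why: Williamson-type O-alkylation of the phenol by the reactive α-chloro ether gives the methoxymethyl ether, which should tolerate the later enolate, Mitsunobu and organolithium conditions and can be removed last with mild acid.

Step 2
Reactants: 2 3,4-dimethoxy-5-(methoxymethoxy)benzaldehyde; 3 N-methoxy-N-methylacetamide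
Product: 6 racemic 3-[3,4-dimethoxy-5-(methoxymethoxy)phenyl]-3-hydroxy-N-methoxy-N-methylpropanamide, via lithium amide enolate 4 (not isolated), via lithium aldolate 5 (not isolated)
Conditions: LiN(i-Pr)2 (LDA), THF, −78 °C, 3; then 2, −78 °C; AcOH quench, −78 °C to rt
Reagents that add atoms: none
Why: Aldol addition of the preformed lithium amide enolate to the non-enolisable aryl aldehyde should be fast at −78 °C, the chelated aldolate resisting retro-aldol until the cold acid quench, and the new carbinol centre is left racemic because step 3 erases it.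

Step 3
Reactants: 6 racemic 3-[3,4-dimethoxy-5-(methoxymethoxy)phenyl]-3-hydroxy-N-methoxy-N-methylpropanamide
Product: 7 3-[3,4-dimethoxy-5-(methoxymethoxy)phenyl]-N-methoxy-N-methyl-3-oxopropanamide
Conditions: Dess–Martin periodinane (1.2 equiv), CH2Cl2, 0 °C to rt
Reagents that add atoms: none
Why: Dess–Martin oxidation of the secondary benzylic alcohol runs under nearly neutral conditions that spare the acetal and the N–O bond, and is a standard way to turn aldols into β-dicarbonyl compounds without retro-aldol cleavage.

Step 4
Reactants: 7 3-[3,4-dimethoxy-5-(methoxymethoxy)phenyl]-N-methoxy-N-methyl-3-oxopropanamide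
Product: 8 (3R)-3-[3,4-dimethoxy-5-(methoxymethoxy)phenyl]-3-hydroxy-N-methoxy-N-methylpropanamide
Conditions: RuCl[(R,R)-TsDPEN](p-cymene) (1 mol %; TsDPEN = N-tosyl-1,2-diphenylethylenediamine), HCO2H/Et3N (5:2), DMF, 30 °C
Reagents that add atoms: none
Why: In this Noyori asymmetric transfer hydrogenation of an aryl ketone the (R,R)-ligated ruthenium hydride transfers hydride and proton through the six-membered outer-sphere transition state with ring B held against the p-cymene ligand by a CH/π contact, which for aryl alkyl ketones should give the (R)-carbinol, while loss of CO2 makes the reduction irreversible and the amide, the N–O bond and the acetal are not touched.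

Step 5
Reactants: 9 2,3-dimethoxyphenol
Product: 10 6-bromo-2,3-dimethoxyphenol
Conditions: t-BuNH2 (2 equiv), Br2 (1 equiv), toluene, −30 °C; then 9, −78 °C to rt
Reagents that add atoms: bromine, BrBr
Why: Amine-mediated ortho-bromination of a phenol, in which N-bromo-tert-butylamine made in the flask is hydrogen-bonded to the phenolic OH and delivers bromine to the only free ortho carbon, C6, which is also para to the 3-methoxy group, at a temperature where attack at C4 and double bromination should be slow.

Step 6
Reactants: 8 (3R)-3-[3,4-dimethoxy-5-(methoxymethoxy)phenyl]-3-hydroxy-N-methoxy-N-methylpropanamide; 10 6-bromo-2,3-dimethoxyphenol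
Product: 12 (3S)-3-(6-bromo-2,3-dimethoxyphenoxy)-3-[3,4-dimethoxy-5-(methoxymethoxy)phenyl]-N-methoxy-N-methylpropanamide, via alkoxytriphenylphosphonium aryloxide 11 (not isolated)
Conditions: PPh3, DIAD (added slowly), toluene, 0 °C to rt
Reagents that add atoms: none
Why: In this Mitsunobu etherification the carbinol is activated as the alkoxyphosphonium ion 11 and displaced from the rear by the aryloxide of 10 (acidic enough because of the ortho bromine), so the (R)-carbinol should become the (S)-ether by SN2 inversion, the weakly acidic α-hydrogens of the amide slowing elimination and the out-of-plane 4-methoxy group of ring B (flanked by two oxygen substituents) limiting ionisation to a benzylic cation.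

Step 7
Reactants: 12 (3S)-3-(6-bromo-2,3-dimethoxyphenoxy)-3-[3,4-dimethoxy-5-(methoxymethoxy)phenyl]-N-methoxy-N-methylpropanamide
Product: 15 (2S)-2-[3,4-dimethoxy-5-(methoxymethoxy)phenyl]-7,8-dimethoxy-2,3-dihydro-4H-chromen-4-one, via aryllithium 13 (not isolated), via lithium hemiaminal alkoxide 14 (not isolated)
Conditions: t-BuLi (2.1 equiv), THF, −90 °C, then −78 °C; AcOH quench at −78 °C, then aqueous NaHCO3 work-up
Reagents that add atoms: none
Why: tert-Butyllithium should exchange the bromine at the future C4a within minutes at −90 °C, much faster than it adds to the amide or removes an α-proton, and the second equivalent destroys the tert-butyl bromide formed so that aryllithium 13 is neither alkylated nor protonated by it. The aryllithium, held next to O1, attacks the amide carbonyl in a 6-exo-trig closure that forms the C4–C4a bond and ring C, and the five-membered lithium chelate with the N-methoxy oxygen keeps adduct 14 tetrahedral until the quench, so no ketone is exposed to base. This is a Parham cyclisation, the reaction type known for 3-(2-bromoaryloxy)propanoic acid derivatives giving chroman-4-ones. No stereocentre is created; C2 lies outside the bonds that change and keeps its (S) configuration as long as neither α-deprotonation with loss of the aryloxide nor deprotonation at C2 intervenes. The chemoselectivity needed, exchange and ring closure ahead of enolisation, is secured by the low temperature, the bulk of the base and the intramolecular position of the electrophile, and the site of acylation is fixed by the bromine, so ring B cannot be acylated. No acid is present, so the ionisable C2–O1 benzylic ether stays intact.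

Step 8
Reactants: 15 (2S)-2-[3,4-dimethoxy-5-(methoxymethoxy)phenyl]-7,8-dimethoxy-2,3-dihydro-4H-chromen-4-one
Product: 16 (2S)-2-(3-hydroxy-4,5-dimethoxyphenyl)-7,8-dimethoxy-2,3-dihydro-4H-chromen-4-one
Conditions: HCl (1.25 M in MeOH), MeOH, 0 °C to rt
Reagents that add atoms: none
Why: Acid-catalysed methanolysis of the aryl methoxymethyl acetal runs through an oxocarbenium ion at the acetal carbon and is much easier than protonation of O1, a weakly basic vinylogous ester oxygen conjugated with the C4 carbonyl, so at room temperature the C2–O1 bond and the (S) configuration should be kept.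

## Compound list

1 | 3-hydroxy-4,5-dimethoxybenzaldehyde | COc1cc(C=O)cc(O)c1OC | starting material
2 | 3,4-dimethoxy-5-(methoxymethoxy)benzaldehyde | COc1cc(C=O)cc(OCOC)c1OC | intermediate
3 | N-methoxy-N-methylacetamide | CC(=O)N(C)OC | starting material
4 | lithium 1-[methoxy(methyl)amino]ethen-1-olate (amide enolate) | C=C([O-])N(C)OC.[Li+] | intermediate
5 | lithium 1-[3,4-dimethoxy-5-(methoxymethoxy)phenyl]-3-[methoxy(methyl)amino]-3-oxopropan-1-olate (racemic aldolate) | COc1cc(C([O-])CC(=O)N(C)OC)cc(OCOC)c1OC.[Li+] | intermediate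
6 | racemic 3-[3,4-dimethoxy-5-(methoxymethoxy)phenyl]-3-hydroxy-N-methoxy-N-methylpropanamide | COc1cc(C(O)CC(=O)N(C)OC)cc(OCOC)c1OC | intermediate
7 | 3-[3,4-dimethoxy-5-(methoxymethoxy)phenyl]-N-methoxy-N-methyl-3-oxopropanamide | COc1cc(C(=O)CC(=O)N(C)OC)cc(OCOC)c1OC | intermediate
8 | (3R)-3-[3,4-dimethoxy-5-(methoxymethoxy)phenyl]-3-hydroxy-N-methoxy-N-methylpropanamide | COc1cc([C@@H](CC(=O)N(C)OC)O)cc(OCOC)c1OC | intermediate
9 | 2,3-dimethoxyphenol | COc1cccc(O)c1OC | starting material
10 | 6-bromo-2,3-dimethoxyphenol | COc1ccc(Br)c(O)c1OC | intermediate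
11 | (R)-alkoxytriphenylphosphonium ion of 8, paired with the 6-bromo-2,3-dimethoxyphenoxide | COc1cc([C@@H](CC(=O)N(C)OC)O[P+](c2ccccc2)(c2ccccc2)c2ccccc2)cc(OCOC)c1OC.COc1ccc(Br)c([O-])c1OC | intermediate
12 | (3S)-3-(6-bromo-2,3-dimethoxyphenoxy)-3-[3,4-dimethoxy-5-(methoxymethoxy)phenyl]-N-methoxy-N-methylpropanamide | COc1cc([C@H](CC(=O)N(C)OC)Oc2c(Br)ccc(OC)c2OC)cc(OCOC)c1OC | intermediate
13 | (3S)-3-(6-lithio-2,3-dimethoxyphenoxy)-3-[3,4-dimethoxy-5-(methoxymethoxy)phenyl]-N-methoxy-N-methylpropanamide (aryllithium) | COc1cc([C@H](CC(=O)N(C)OC)Oc2c([Li])ccc(OC)c2OC)cc(OCOC)c1OC | intermediate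
14 | lithium (2S)-2-[3,4-dimethoxy-5-(methoxymethoxy)phenyl]-7,8-dimethoxy-4-[methoxy(methyl)amino]chroman-4-olate (C4 configuration not defined) | COc1cc([C@@H]2CC([O-])(N(C)OC)c3ccc(OC)c(OC)c3O2)cc(OCOC)c1OC.[Li+] | intermediate
15 | (2S)-2-[3,4-dimethoxy-5-(methoxymethoxy)phenyl]-7,8-dimethoxy-2,3-dihydro-4H-chromen-4-one | COc1cc([C@@H]2CC(=O)c3ccc(OC)c(OC)c3O2)cc(OCOC)c1OC | intermediate
16 | (2S)-2-(3-hydroxy-4,5-dimethoxyphenyl)-7,8-dimethoxy-2,3-dihydro-4H-chromen-4-one (CNP0402697.1) | COc1cc([C@@H]2CC(=O)c3ccc(OC)c(OC)c3O2)cc(O)c1OC | target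

## Step count and risks

Total step count: 8. Longest linear sequence: 7 (steps 1, 2, 3, 4, 6, 7, 8); step 5 is the one-step branch to the ring A partner.

The three steps most likely to fail:

**Step 7 (Parham cyclisation).** The organolithium, or the aryllithium once formed, may remove an α-proton of the amide, after which the aryloxide is expelled (β-elimination to a cinnamamide). The aryllithium may also be protonated before it closes the ring, giving debromination without cyclisation.

Fallback, from 8 and 10, returning at 15: ring C would be closed through the O1–C2 bond instead, after the C4–C4a bond has been made intermolecularly.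
- Carbinol 8 would be silylated (TBSCl, imidazole, DMF, rt) to (3R)-3-(tert-butyldimethylsilyloxy)-3-[3,4-dimethoxy-5-(methoxymethoxy)phenyl]-N-methoxy-N-methylpropanamide F1.
- Phenol 10 would be turned into its lithium 2-lithiophenoxide (n-BuLi, 2.2 equiv, Et2O/THF, −78 to 0 °C) and acylated by F1 to give (3R)-3-(tert-butyldimethylsilyloxy)-3-[3,4-dimethoxy-5-(methoxymethoxy)phenyl]-1-(2-hydroxy-3,4-dimethoxyphenyl)propan-1-one F2. The β-leaving group is now a silyloxide, far poorer than the aryloxide, so elimination should no longer compete.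
- HF·pyridine (THF, 0 °C) would free (3R)-3-[3,4-dimethoxy-5-(methoxymethoxy)phenyl]-3-hydroxy-1-(2-hydroxy-3,4-dimethoxyphenyl)propan-1-one F3.
- An intramolecular Mitsunobu reaction (PPh3, DIAD, THF, 0 °C) would let the ring A phenol displace the activated (R)-carbinol with inversion, giving 15 with the (2S) configuration.

**Step 6 (Mitsunobu etherification).** The activated carbinol may eliminate to the cinnamamide, the doubly ortho-substituted phenoxide may displace slowly so that the azodicarboxylate-derived hydrazide is alkylated instead, and partial ionisation at the benzylic carbon may erode the configuration.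

Fallback, from 2 and 10, returning at 12: the etherification would be run on a carbinol that has no carbonyl group, and the amide built afterwards.
- Brown allylation of aldehyde 2 with (+)-B-allyldiisopinocampheylborane (from (+)-B-methoxydiisopinocampheylborane and allylmagnesium bromide; Et2O, −78 °C; then NaOH, H2O2) should give (1R)-1-[3,4-dimethoxy-5-(methoxymethoxy)phenyl]but-3-en-1-ol F4.
- Mitsunobu reaction of F4 with 10 (PPh3, DIAD, toluene, 0 °C) should give, with inversion, 1-bromo-2-{[(1S)-1-[3,4-dimethoxy-5-(methoxymethoxy)phenyl]but-3-en-1-yl]oxy}-3,4-dimethoxybenzene F5.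
- Lemieux–Johnson cleavage (K2OsO4·2H2O cat., NaIO4, 2,6-lutidine, dioxane/H2O) would give (3S)-3-(6-bromo-2,3-dimethoxyphenoxy)-3-[3,4-dimethoxy-5-(methoxymethoxy)phenyl]propanal F6, which would be used crude because it can eliminate.
- Pinnick oxidation (NaClO2, NaH2PO4, 2-methyl-2-butene, t-BuOH/H2O) would give (3S)-3-(6-bromo-2,3-dimethoxyphenoxy)-3-[3,4-dimethoxy-5-(methoxymethoxy)phenyl]propanoic acid F7.
- Amide coupling (MeNHOMe·HCl, EDC·HCl, HOBt, N-methylmorpholine, CH2Cl2, 0 °C) would give 12.

**Step 5 (ortho-bromination).** Bromination may go para to the hydroxyl group (at C4, next to the 3-methoxy group), or twice, giving a regioisomer mixture that is hard to separate.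

Fallback, from 9, returning at 10: the position would be fixed by directed ortho-metalation instead of electrophilic substitution.
- Phenol 9 would be protected (MOMCl, i-Pr2NEt, CH2Cl2) as 1,2-dimethoxy-3-(methoxymethoxy)benzene F8.
- Lithiation (n-BuLi, THF, 0 °C) should occur next to the methoxymethoxy group, the stronger director, and quenching with 1,2-dibromotetrachloroethane at −78 °C would give 1-bromo-3,4-dimethoxy-2-(methoxymethoxy)benzene F9.
- HCl in MeOH at rt would remove the acetal and give 10.

## Further compounds

F1 | step 7 | (3R)-3-(tert-butyldimethylsilyloxy)-3-[3,4-dimethoxy-5-(methoxymethoxy)phenyl]-N-methoxy-N-methylpropanamide | COc1cc([C@@H](CC(=O)N(C)OC)O[Si](C)(C)C(C)(C)C)cc(OCOC)c1OC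
F2 | step 7 | (3R)-3-(tert-butyldimethylsilyloxy)-3-[3,4-dimethoxy-5-(methoxymethoxy)phenyl]-1-(2-hydroxy-3,4-dimethoxyphenyl)propan-1-one | COc1cc([C@@H](CC(=O)c2ccc(OC)c(OC)c2O)O[Si](C)(C)C(C)(C)C)cc(OCOC)c1OC
F3 | step 7 | (3R)-3-[3,4-dimethoxy-5-(methoxymethoxy)phenyl]-3-hydroxy-1-(2-hydroxy-3,4-dimethoxyphenyl)propan-1-one | COc1cc([C@@H](CC(=O)c2ccc(OC)c(OC)c2O)O)cc(OCOC)c1OC
F4 | step 6 | (1R)-1-[3,4-dimethoxy-5-(methoxymethoxy)phenyl]but-3-en-1-ol | COc1cc([C@@H](CC=C)O)cc(OCOC)c1OC
F5 | step 6 | 1-bromo-2-{[(1S)-1-[3,4-dimethoxy-5-(methoxymethoxy)phenyl]but-3-en-1-yl]oxy}-3,4-dimethoxybenzene | COc1cc([C@H](CC=C)Oc2c(Br)ccc(OC)c2OC)cc(OCOC)c1OC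
F6 | step 6 | (3S)-3-(6-bromo-2,3-dimethoxyphenoxy)-3-[3,4-dimethoxy-5-(methoxymethoxy)phenyl]propanal | COc1cc([C@H](CC=O)Oc2c(Br)ccc(OC)c2OC)cc(OCOC)c1OC
F7 | step 6 | (3S)-3-(6-bromo-2,3-dimethoxyphenoxy)-3-[3,4-dimethoxy-5-(methoxymethoxy)phenyl]propanoic acid | COc1cc([C@H](CC(=O)O)Oc2c(Br)ccc(OC)c2OC)cc(OCOC)c1OC
F8 | step 5 | 1,2-dimethoxy-3-(methoxymethoxy)benzene | COCOc1cccc(OC)c1OC
F9 | step 5 | 1-bromo-3,4-dimethoxy-2-(methoxymethoxy)benzene | COCOc1c(Br)ccc(OC)c1OC
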